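**Retrosynthetic overview**
1. The target is a benzylic ester. Ring A is atraric acid (methyl 2,4-dihydroxy-3,6-dimethylbenzoate) oxidised at its C6 methyl group; ring B is atranol (2,6-dihydroxy-4-methylbenzaldehyde, made here from orcinol) plus one carboxyl carbon. Both benzene rings are bought intact, so no ring is formed.
2. Key disconnection: the bond between the ester carbonyl carbon and the ring B carbon that carries it. That carbon is supplied as CO2 and is inserted in one pot between a ring B aryllithium (from C–H lithiation) and the ring A benzylic chloride, a three-component union that makes the C–C bond first and the O–CH2 bond second.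
3. Enabling feature, ring B: the ester-bearing carbon is ortho to a phenolic oxygen, and the formyl carbon and the C-methyl carbon lie on a mirror plane of protected atranol. Its two ring C–H are therefore equivalent and each sits next to an OMOM director.
4. Enabling feature, ring A: the CH2O carbon is ortho to the CO2Me carbon. This makes that methyl the only acidic one (lateral lithiation, then chlorination), and it rules out a free benzylic alcohol, which would close to the phthalide; the oxygen is therefore delivered as a carboxylate.
5. Order: orcinol → bis-MOM ether → C2 formylation → dimethyl acetal; atraric acid → bis-MOM ether → benzylic chloride; three-component union; one acidic step removes four MOM groups and the acetal.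

Key step: step 6

Assumption: the target has no stereocentre and no stereogenic double bond; it is achiral, so the route needs no stereocontrol.

**Step 1**
Reactants: 1 orcinol (5-methylbenzene-1,3-diol, anhydrous)
Product: 2 1,3-bis(methoxymethoxy)-5-methylbenzene
Conditions: NaH (2.4 equiv), MOMCl (2.4 equiv), DMF, 0 °C → rt
Reagents that add atoms: chloromethyl methyl ether, COCCl
Why: Williamson-type O-alkylation of the bis-phenoxide by the reactive α-chloro ether should be clean, and the MOM groups serve later as ortho-directing groups that leave under mild acid.

**Step 2**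
Reactants: 2 1,3-bis(methoxymethoxy)-5-methylbenzene
Product: 5 2,6-bis(methoxymethoxy)-4-methylbenzaldehyde, via aryllithium 3 (not isolated), via lithium hemiaminal alkoxide 4 (not isolated)
Conditions: n-BuLi (1.1 equiv), THF, 0 °C; DMF (1.5 equiv), −78 °C → rt; H2O
Reagents that add atoms: N,N-dimethylformamide, CN(C)C=O
Why: Directed ortho-metalation should take place at the ring C–H between the two OMOM groups, the doubly chelated and most acidic site, and formylation of 3 by DMF (Bouveault-type) stops at the hemiaminal alkoxide 4, which releases the aldehyde only on aqueous work-up.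

**Step 3**
Reactants: 5 2,6-bis(methoxymethoxy)-4-methylbenzaldehyde
Product: 6 2-(dimethoxymethyl)-1,3-bis(methoxymethoxy)-5-methylbenzene
Conditions: HC(OMe)3 (5 equiv), PPTS (5 mol%), MeOH, rt; then Et3N
Reagents that add atoms: trimethyl orthoformate, COC(OC)OC; methanol, CO
Why: Acid-catalysed acetalisation with the orthoformate as water scavenger should be fast for this electron-rich 2,6-dialkoxybenzaldehyde (stabilised oxocarbenium ion), so the weak acid PPTS at room temperature suffices and should leave the aryl MOM ethers intact, while the acetal masks the only group of ring B that an alkyllithium would attack.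

**Step 4**
Reactants: 7 atraric acid (methyl 2,4-dihydroxy-3,6-dimethylbenzoate)
Product: 8 methyl 2,4-bis(methoxymethoxy)-3,6-dimethylbenzoate
Conditions: NaH (2.5 equiv), MOMCl (2.5 equiv), DMF, 0 °C → rt
Reagents that add atoms: chloromethyl methyl ether, COCCl
Why: Williamson-type O-alkylation, in which NaH also deprotonates the hindered, hydrogen-bonded C2 hydroxyl next to the ester, so that both phenols should be capped with groups that tolerate LDA.

**Step 5**
Reactants: 8 methyl 2,4-bis(methoxymethoxy)-3,6-dimethylbenzoate
Product: 10 methyl 6-(chloromethyl)-2,4-bis(methoxymethoxy)-3-methylbenzoate, via benzylic organolithium 9 (not isolated)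
Conditions: LDA (commercial solution, 1.1 equiv), THF, −78 °C; cannulated into C2Cl6 (1.5 equiv), THF, −78 °C; AcOH quench
Reagents that add atoms: hexachloroethane, ClC(Cl)(Cl)C(Cl)(Cl)Cl
Why: Lateral (benzylic) lithiation should be selective because only the C6 methyl, ortho to the ester, gives a conjugated dienolate, and inverse addition to the positive-chlorine donor hexachloroethane should chlorinate that carbon while the excess of halogen source suppresses coupling of the anion with the chloride already formed.

**Step 6**
Reactants: 6 2-(dimethoxymethyl)-1,3-bis(methoxymethoxy)-5-methylbenzene; 10 methyl 6-(chloromethyl)-2,4-bis(methoxymethoxy)-3-methylbenzoate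
Product: 13 [2-(methoxycarbonyl)-3,5-bis(methoxymethoxy)-4-methylphenyl]methyl 3-(dimethoxymethyl)-2,4-bis(methoxymethoxy)-6-methylbenzoate, via aryllithium 11 (not isolated), via lithium carboxylate 12 (not isolated)
Conditions: 6 (1.15 equiv), s-BuLi (1.1 equiv), THF, −78 → −20 °C (no amine additive); CO2 (g), −78 → 0 °C, then Ar purge; 10 (1.0 equiv), n-Bu4NI (10 mol%), DMF, 40 °C
Reagents that add atoms: carbon dioxide, O=C=O
Why: The OMOM oxygen on C3 of 6 delivers s-BuLi to the neighbouring ring C4–H (directed ortho-metalation; C6–H is its mirror image, and the C-methyl group has no ortho director and should not be deprotonated), and the resulting aryllithium 11 adds to CO2, which forms the aryl–carbonyl C–C bond as lithium carboxylate 12. After the excess CO2 is purged, 12 displaces chloride (iodide-catalysed SN2) from the benzylic carbon of 10, which is activated by the ortho CO2Me group, so the carbon of CO2 ends up bonded to ring B on one side and to the ring A benzylic oxygen on the other. The closest known reaction types are the ortho-lithiation–carboxylation of aryl MOM ethers and the O-benzylation of resorcylate carboxylates by 2-(halomethyl)benzoates; run in one pot they amount to a three-component coupling. No ring is closed and no stereocentre is formed. The step needs site selectivity on ring B, secured by the mirror symmetry of 6 and the ortho OMOM director, and chemoselectivity, secured by the order of addition: the organolithium is consumed by CO2 before the ester-bearing electrophile 10 enters, after which the carboxylate is the only nucleophile present. Because the benzylic oxygen of ring A is never a free hydroxyl next to CO2Me, closure to the phthalide cannot compete.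

**Step 7**
Reactants: 13 [2-(methoxycarbonyl)-3,5-bis(methoxymethoxy)-4-methylphenyl]methyl 3-(dimethoxymethyl)-2,4-bis(methoxymethoxy)-6-methylbenzoate
Product: 14 [3,5-dihydroxy-2-(methoxycarbonyl)-4-methylphenyl]methyl 3-formyl-2,4-dihydroxy-6-methylbenzoate (CNP0122264.0)
Conditions: HCl (0.5 M), MeOH–H2O–THF (8:1:1), 40 °C
Reagents that add atoms: water, O
Why: Acid-catalysed solvolysis (transacetalisation) should convert the four aryl MOM ethers into phenols and dimethoxymethane and hydrolyse the dimethyl acetal to the aldehyde, with methanol trapping the methoxymethyl cations before they can alkylate the free ring positions, while the inter-ring ester, a 2,6-disubstituted hydrogen-bonded benzoate of a benzylic alcohol that is not cation-stabilised, should resist acid methanolysis.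

**Compound list**
1 | orcinol (5-methylbenzene-1,3-diol) | Cc1cc(O)cc(O)c1 | starting material
2 | 1,3-bis(methoxymethoxy)-5-methylbenzene | COCOc1cc(C)cc(OCOC)c1 | intermediate
3 | [2,6-bis(methoxymethoxy)-4-methylphenyl]lithium (not isolated) | [Li]c1c(OCOC)cc(C)cc1OCOC | intermediate
4 | lithium (dimethylamino)[2,6-bis(methoxymethoxy)-4-methylphenyl]methanolate (not isolated) | [Li+].[O-]C(N(C)C)c1c(OCOC)cc(C)cc1OCOC | intermediate
5 | 2,6-bis(methoxymethoxy)-4-methylbenzaldehyde | COCOc1cc(C)cc(OCOC)c1C=O | intermediate
6 | 2-(dimethoxymethyl)-1,3-bis(methoxymethoxy)-5-methylbenzene | COCOc1cc(C)cc(OCOC)c1C(OC)OC | intermediate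
7 | atraric acid (methyl 2,4-dihydroxy-3,6-dimethylbenzoate) | COC(=O)c1c(C)cc(O)c(C)c1O | starting material
8 | methyl 2,4-bis(methoxymethoxy)-3,6-dimethylbenzoate | COC(=O)c1c(C)cc(OCOC)c(C)c1OCOC | intermediate
9 | [2-(methoxycarbonyl)-3,5-bis(methoxymethoxy)-4-methylbenzyl]lithium (lithium dienolate, not isolated) | [Li]Cc1cc(OCOC)c(C)c(OCOC)c1C(=O)OC | intermediate
10 | methyl 6-(chloromethyl)-2,4-bis(methoxymethoxy)-3-methylbenzoate | COC(=O)c1c(CCl)cc(OCOC)c(C)c1OCOC | intermediate
11 | [3-(dimethoxymethyl)-2,4-bis(methoxymethoxy)-6-methylphenyl]lithium (not isolated) | [Li]c1c(C)cc(OCOC)c(C(OC)OC)c1OCOC | intermediate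
12 | lithium 3-(dimethoxymethyl)-2,4-bis(methoxymethoxy)-6-methylbenzoate (not isolated) | [Li+].[O-]C(=O)c1c(C)cc(OCOC)c(C(OC)OC)c1OCOC | intermediate
13 | [2-(methoxycarbonyl)-3,5-bis(methoxymethoxy)-4-methylphenyl]methyl 3-(dimethoxymethyl)-2,4-bis(methoxymethoxy)-6-methylbenzoate | COC(=O)c1c(COC(=O)c2c(C)cc(OCOC)c(C(OC)OC)c2OCOC)cc(OCOC)c(C)c1OCOC | intermediate
14 | [3,5-dihydroxy-2-(methoxycarbonyl)-4-methylphenyl]methyl 3-formyl-2,4-dihydroxy-6-methylbenzoate | COC(=O)c1c(COC(=O)c2c(C)cc(O)c(C=O)c2O)cc(O)c(C)c1O | target

**Step count and risks**
Total step count: 7. Longest linear sequence: 5 steps (1, 2, 3, 6, 7); the ring A branch (steps 4, 5) joins at step 6.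

Steps most likely to fail:

1. Step 5. The benzylic anion 9 may couple with the chloride already formed, may be chlorinated twice after proton exchange with the product, or may attack the ester of a second molecule. The fallback is radical instead of anionic functionalisation and sets out from 7. Acetylation (Ac2O, pyridine, DMAP cat., rt) should give methyl 2,4-diacetoxy-3,6-dimethylbenzoate F1. Wohl–Ziegler bromination (NBS, AIBN, PhCF3, 80 °C) should give methyl 2,4-diacetoxy-6-(bromomethyl)-3-methylbenzoate F2; any isomer brominated at the C3 methyl would be removed by chromatography. F2 then takes the place of 10 in the O-alkylation by carboxylate 12 and should give [3,5-diacetoxy-2-(methoxycarbonyl)-4-methylphenyl]methyl 3-(dimethoxymethyl)-2,4-bis(methoxymethoxy)-6-methylbenzoate F3. Acidic methanolysis (HCl, MeOH, 40 °C, then water) removes the acetyl, MOM and acetal groups, and the fallback comes back to the route at 14.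

2. Step 6. Metalation may go astray (benzylic methyl or acetal C–H instead of the ring C–H) or stay incomplete at the hindered site, which would also leave alkyllithium that ends as a competing carboxylate. The fallback uses halogen–lithium exchange at a pre-set site instead of C–H lithiation and sets out from 5. Electrophilic bromination (NBS, MeCN, rt; the two free ring positions are equivalent) should give 3-bromo-2,6-bis(methoxymethoxy)-4-methylbenzaldehyde F4. Acetalisation as in step 3 should give 1-bromo-3-(dimethoxymethyl)-2,4-bis(methoxymethoxy)-6-methylbenzene F5. Bromine–lithium exchange (t-BuLi, 2 equiv, THF, −78 °C) converts F5 into aryllithium 11, where the fallback comes back to the route; CO2 and then 10 follow as in step 6.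

3. Step 7. Five acid-labile groups must leave without methanolysis of the inter-ring ester, and the methoxymethyl cations or formaldehyde equivalents may alkylate the free positions of the unmasked resorcinol rings. The fallback is stepwise and aprotic in its second stage, and sets out from 13. Mild hydrolysis (PPTS, acetone–H2O, rt) should cleave only the acetal and give [2-(methoxycarbonyl)-3,5-bis(methoxymethoxy)-4-methylphenyl]methyl 3-formyl-2,4-bis(methoxymethoxy)-6-methylbenzoate F6. Bromodimethylborane (CH2Cl2, −78 °C, then aq. NaHCO3) then cleaves the four MOM ethers through boron-complexed oxonium ions, the methoxymethyl groups leaving as the bromo ether and not as formaldehyde; the fallback comes back to the route at 14.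

**Further compounds**
F1 | step 5 | methyl 2,4-diacetoxy-3,6-dimethylbenzoate | COC(=O)c1c(C)cc(OC(C)=O)c(C)c1OC(C)=O
F2 | step 5 | methyl 2,4-diacetoxy-6-(bromomethyl)-3-methylbenzoate | COC(=O)c1c(CBr)cc(OC(C)=O)c(C)c1OC(C)=O
F3 | step 5 | [3,5-diacetoxy-2-(methoxycarbonyl)-4-methylphenyl]methyl 3-(dimethoxymethyl)-2,4-bis(methoxymethoxy)-6-methylbenzoate | COC(=O)c1c(COC(=O)c2c(C)cc(OCOC)c(C(OC)OC)c2OCOC)cc(OC(C)=O)c(C)c1OC(C)=O
F4 | step 6 | 3-bromo-2,6-bis(methoxymethoxy)-4-methylbenzaldehyde | O=Cc1c(OCOC)cc(C)c(Br)c1OCOC
F5 | step 6 | 1-bromo-3-(dimethoxymethyl)-2,4-bis(methoxymethoxy)-6-methylbenzene | COC(OC)c1c(OCOC)cc(C)c(Br)c1OCOC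
F6 | step 7 | [2-(methoxycarbonyl)-3,5-bis(methoxymethoxy)-4-methylphenyl]methyl 3-formyl-2,4-bis(methoxymethoxy)-6-methylbenzoate | COC(=O)c1c(COC(=O)c2c(C)cc(OCOC)c(C=O)c2OCOC)cc(OCOC)c(C)c1OCOC
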